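Each half is numbered as a naphthalene: OH at C1, acetyl at C2, methyl at C3, biaryl bond at C4, OH at C6 and C8; ring A is C4a–C8a, ring B is C1–C4 plus C4a and C8a. The chain C3(Me)–C4–C4′–C3′(Me), carrying on each C4 one further acetyl (C1 and the later C2), is tetraacetylethane, and ring A is a 3,5-dimethoxybenzyne. The key step inserts two such arynes, from an ortho-silylaryl triflate, into the two CH–acetyl bonds of the tetraketone, making C4–C4a and C1–C8a on both sides at once. Aldol aromatisation, a Fries shift of acetyl to C2 and demethylation finish the route.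

Key step: step 5

Assumption: the biaryl axis of the target is drawn without configuration, so the racemate is the goal; binaphthyl names below keep the numbering given above (junction C4–C4′), and the tetraketone is drawn in its keto form although it is largely a bis-enol.

Step 1
Reactants: 1 3,5-dimethoxyphenol
Product: 2 3,5-dimethoxyphenyl N-(propan-2-yl)carbamate
Conditions: i-PrNCO, Et3N (cat.), CH2Cl2, rt
Reagents that add atoms: isopropyl isocyanate, CC(C)N=C=O
Why: Amine-catalysed addition of the phenol O–H to the isocyanate (carbamoylation) should give the N-monoalkyl carbamate, a strong ortho-directing group that can later be removed under mild base.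

Step 2
Reactants: 2 3,5-dimethoxyphenyl N-(propan-2-yl)carbamate
Product: 6 3,5-dimethoxy-2-(trimethylsilyl)phenyl N-(propan-2-yl)carbamate, via N-TBS carbamate 3 (not isolated), via ortho-lithiated N-TBS carbamate 4 (not isolated), via N-TBS ortho-TMS carbamate 5 (not isolated)
Conditions: TBSOTf, TMEDA, Et2O, 0 °C → rt; n-BuLi, TMEDA, −78 °C; TMSCl, −78 °C → rt; aq. NaHSO4
Reagents that add atoms: chlorotrimethylsilane, C[Si](C)(C)Cl
Why: Directed ortho metalation: after in-flask N-silylation of the carbamate N–H, n-BuLi should remove the proton at C2, which is activated jointly by the carbamate and the adjacent methoxy group, TMSCl traps the aryllithium at −78 °C before an anionic Fries shift can set in, and the labile N–Si bond is hydrolysed on acidic work-up.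

Step 3
Reactants: 6 3,5-dimethoxy-2-(trimethylsilyl)phenyl N-(propan-2-yl)carbamate
Product: 8 3,5-dimethoxy-2-(trimethylsilyl)phenyl trifluoromethanesulfonate, via silylphenol 7 (not isolated)
Conditions: DBU, Et2NH, MeCN, 40 °C; then PhNTf2, rt
Reagents that add atoms: N-phenylbis(trifluoromethanesulfonimide), O=S(=O)(N(c1ccccc1)S(=O)(=O)C(F)(F)F)C(F)(F)F
Why: Base-induced E1cB cleavage of the N–H carbamate (loss of isopropyl isocyanate, trapped by Et2NH as a urea) should free the phenoxide, which is O-sulfonylated by PhNTf2 in the same flask (triflation), so the protodesilylation-prone silylphenol is never handled.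

Step 4
Reactants: 9 pentane-2,4-dione (two equivalents)
Product: 11 3,4-diacetylhexane-2,5-dione, via sodium pentane-2,4-dionate 10 (not isolated)
Conditions: NaH, THF, 0 °C; then I2 (0.5 equiv), 0 °C → rt
Reagents that add atoms: none
Why: Oxidative enolate dimerisation: iodine should oxidise the sodium enolate and join two enolate carbons, which become C4 and C4′ of the target.

Step 5
Reactants: 8 3,5-dimethoxy-2-(trimethylsilyl)phenyl trifluoromethanesulfonate (about 2.5 equiv), 11 3,4-diacetylhexane-2,5-dione
Product: 14 3,4-bis(2-acetyl-3,5-dimethoxyphenyl)hexane-2,5-dione, via 3,5-dimethoxybenzyne 12 (not isolated), via mono-insertion triketone 13 (not isolated)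
Conditions: CsF (6 equiv), MeCN, rt → 50 °C, 8 added slowly
Reagents that add atoms: none
Why: Fluoride attack on silicon expels triflate to give aryne 12; the caesium enolate carbon of one 1,3-diketone unit (future C4) adds to the aryne carbon remote from the flanking methoxy group (future C4a), the aryl anion at C8a adds to an acetyl carbonyl on that same carbon, and the benzocyclobutenoxide opens by retro-aldol cleavage so that this acetyl (C1 with the future C2) ends on C8a; the second diketone unit of 13 then reacts in the same way to give 14. The closest known reaction type is the fluoride-induced aryne acyl-alkylation (C–C sigma-bond insertion) of beta-diketones and beta-ketoesters, which includes alpha-substituted substrates and 3-alkoxyarynes. No ring is closed in the product; the only ring formed is the transient four-membered alkoxide, closed by 4-exo-trig addition and opened again at once. The two stereocentres (C4 and C4′, hexanedione C3 and C4) should arise by uncontrolled protonation of the product enolates, giving a meso/racemic mixture, and both are erased on aromatisation in step 6. The step needs regioselective addition to the aryne, which the methoxy group next to C8a secures by inductive stabilisation of the ortho aryl anion, and it needs the aryl anion to choose the acetyl on its own carbon, which is helped because the untouched diketone unit sits as its chelated enol or caesium enolate and so offers neither a free ketone nor a fast proton source.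

Step 6
Reactants: 14 3,4-bis(2-acetyl-3,5-dimethoxyphenyl)hexane-2,5-dione
Product: 16 6,6′,8,8′-tetramethoxy-3,3′-dimethyl-4,4′-binaphthalene-1,1′-diol, via bis-aldol adduct 15 (not isolated)
Conditions: KOH, MeOH, rt → 50 °C, argon; then aq. HCl
Reagents that add atoms: none
Why: Twofold intramolecular aldol condensation: the enolate of each aryl methyl ketone (C2) should add to the aliphatic ketone on the adjacent benzylic carbon (C3) in a six-membered closure, and loss of water with enolisation gives the aromatic 1-naphthol, an irreversible sink that removes both stereocentres, while the hindered, electron-rich aryl ketone is the poorer electrophile and so disfavours the isomeric 2-naphthol.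

Step 7
Reactants: 16 6,6′,8,8′-tetramethoxy-3,3′-dimethyl-4,4′-binaphthalene-1,1′-diol
Product: 17 6,6′,8,8′-tetramethoxy-3,3′-dimethyl-4,4′-binaphthalene-1,1′-diyl diacetate
Conditions: Ac2O, pyridine, DMAP (cat.), CH2Cl2, rt
Reagents that add atoms: acetic anhydride, CC(=O)OC(C)=O
Why: Nucleophile-catalysed O-acylation should esterify both naphthols and so load exactly one acetyl per half for the next step.

Step 8
Reactants: 17 6,6′,8,8′-tetramethoxy-3,3′-dimethyl-4,4′-binaphthalene-1,1′-diyl diacetate
Product: 18 1,1′-(1,1′-dihydroxy-6,6′,8,8′-tetramethoxy-3,3′-dimethyl-4,4′-binaphthalene-2,2′-diyl)di(ethan-1-one)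
Conditions: Sc(OTf)3 (20 mol%), toluene, 100 °C
Reagents that add atoms: none
Why: Lewis-acid-catalysed Fries rearrangement should move each acetyl from O1 to C2, the only open ortho or para position of ring B because C4 is the biaryl carbon, with the chelated ortho-hydroxyaryl ketone as thermodynamic product and with C5 (peri to the biaryl bond) and C7 (between two methoxy groups) of ring A shielded.

Step 9
Reactants: 18 1,1′-(1,1′-dihydroxy-6,6′,8,8′-tetramethoxy-3,3′-dimethyl-4,4′-binaphthalene-2,2′-diyl)di(ethan-1-one)
Product: 19 1,1′-(1,1′,6,6′,8,8′-hexahydroxy-3,3′-dimethyl-4,4′-binaphthalene-2,2′-diyl)di(ethan-1-one)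
Conditions: BBr3 (excess), CH2Cl2, −78 °C → rt; then MeOH, H2O
Reagents that add atoms: none
Why: Lewis-acid ether cleavage (BBr3 demethylation) should remove all four methyl groups, the C8 ethers peri to the chelated C1 hydroxyl first and the C6 ethers with the excess at room temperature, while the aryl ketones and the biaryl bond stay untouched and no stereocentre is involved.

Compound list
1 | 3,5-dimethoxyphenol | COc1cc(O)cc(OC)c1 | starting material
2 | 3,5-dimethoxyphenyl N-(propan-2-yl)carbamate | COc1cc(OC)cc(OC(=O)NC(C)C)c1 | intermediate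
3 | 3,5-dimethoxyphenyl N-[tert-butyl(dimethyl)silyl]-N-(propan-2-yl)carbamate (formed in the flask) | COc1cc(OC)cc(OC(=O)N(C(C)C)[Si](C)(C)C(C)(C)C)c1 | intermediate
4 | 2-lithio-3,5-dimethoxyphenyl N-[tert-butyl(dimethyl)silyl]-N-(propan-2-yl)carbamate (formed in the flask) | COc1cc(OC)c([Li])c(OC(=O)N(C(C)C)[Si](C)(C)C(C)(C)C)c1 | intermediate
5 | 3,5-dimethoxy-2-(trimethylsilyl)phenyl N-[tert-butyl(dimethyl)silyl]-N-(propan-2-yl)carbamate (formed in the flask) | COc1cc(OC)c([Si](C)(C)C)c(OC(=O)N(C(C)C)[Si](C)(C)C(C)(C)C)c1 | intermediate
6 | 3,5-dimethoxy-2-(trimethylsilyl)phenyl N-(propan-2-yl)carbamate | COc1cc(OC)c([Si](C)(C)C)c(OC(=O)NC(C)C)c1 | intermediate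
7 | 3,5-dimethoxy-2-(trimethylsilyl)phenol (formed in the flask) | COc1cc(O)c([Si](C)(C)C)c(OC)c1 | intermediate
8 | 3,5-dimethoxy-2-(trimethylsilyl)phenyl trifluoromethanesulfonate | COc1cc(OC)c([Si](C)(C)C)c(OS(=O)(=O)C(F)(F)F)c1 | intermediate
9 | pentane-2,4-dione | CC(=O)CC(C)=O | starting material
10 | sodium pentane-2,4-dionate (formed in the flask) | CC(=O)C=C(C)[O-].[Na+] | intermediate
11 | 3,4-diacetylhexane-2,5-dione | CC(=O)C(C(C)=O)C(C(C)=O)C(C)=O | intermediate
12 | 3,5-dimethoxybenzyne (formed in the flask) | COC1=CC(OC)=CC#C1 | intermediate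
13 | 3-acetyl-4-(2-acetyl-3,5-dimethoxyphenyl)hexane-2,5-dione (formed in the flask, racemic) | CC(=O)C(C(C)=O)C(C(C)=O)c1cc(OC)cc(OC)c1C(C)=O | intermediate
14 | 3,4-bis(2-acetyl-3,5-dimethoxyphenyl)hexane-2,5-dione (meso/racemic mixture) | CC(=O)C(c1cc(OC)cc(OC)c1C(C)=O)C(C(C)=O)c1cc(OC)cc(OC)c1C(C)=O | intermediate
15 | 3,3′-dihydroxy-6,6′,8,8′-tetramethoxy-3,3′-dimethyl-3,3′,4,4′-tetrahydro-4,4′-binaphthalene-1,1′(2H,2′H)-dione (formed in the flask, mixture of stereoisomers) | CC1(O)CC(=O)c2c(OC)cc(OC)cc2C1C1c2cc(OC)cc(OC)c2C(=O)CC1(C)O | intermediate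
16 | 6,6′,8,8′-tetramethoxy-3,3′-dimethyl-4,4′-binaphthalene-1,1′-diol (racemic axis) | Cc1cc(O)c2c(OC)cc(OC)cc2c1-c1c(C)cc(O)c2c(OC)cc(OC)cc12 | intermediate
17 | 6,6′,8,8′-tetramethoxy-3,3′-dimethyl-4,4′-binaphthalene-1,1′-diyl diacetate (racemic axis) | CC(=O)Oc1cc(C)c(-c2c(C)cc(OC(C)=O)c3c(OC)cc(OC)cc23)c2cc(OC)cc(OC)c12 | intermediate
18 | 1,1′-(1,1′-dihydroxy-6,6′,8,8′-tetramethoxy-3,3′-dimethyl-4,4′-binaphthalene-2,2′-diyl)di(ethan-1-one) (racemic axis) | CC(=O)c1c(C)c(-c2c(C)c(C(C)=O)c(O)c3c(OC)cc(OC)cc23)c2cc(OC)cc(OC)c2c1O | intermediate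
19 | 1,1′-(1,1′,6,6′,8,8′-hexahydroxy-3,3′-dimethyl-4,4′-binaphthalene-2,2′-diyl)di(ethan-1-one), CNP0138820.0 (axis unspecified) | CC(=O)c1c(C)c(-c2c(C)c(C(C)=O)c(O)c3c(O)cc(O)cc23)c2cc(O)cc(O)c2c1O | target

Total step count: 9. Longest linear sequence: 8 steps (steps 1, 2, 3, 5, 6, 7, 8, 9 from compound 1); step 4 is a one-step branch that joins at step 5.

Steps most likely to fail

1. Step 5. The enolate carbon that must arylate already carries the second diketone unit, so C-arylation is crowded and O-arylation may compete. The aryl anion may also be lost by proton transfer, or by five-membered addition to a ketone on the neighbouring carbon instead of four-membered addition to its own acetyl. This is most exposed in the second insertion, when the first side already holds a free ketone. The acidic benzylic C–H of the product may be arylated again. Fallback: setting out from 8 and 9, one aryne would be inserted into pentane-2,4-dione itself (CsF, MeCN, rt) to give 1-(2-acetyl-3,5-dimethoxyphenyl)propan-2-one F1. Its benzylic enolate (LiN(i-Pr)2, THF, −78 °C) would then be coupled oxidatively with CuCl2 (or 0.5 equiv I2), which forms the C4–C4′ bond last and comes back to the route at 14.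

2. Step 8. The acetyl may be transferred between molecules onto ring A (C5 or C7), migration to the crowded C2 (between O1 and the C3 methyl) may stall, or the acetyl may simply be lost to return the naphthol. Fallback: setting out from 16, magnesium-phenoxide-directed ortho-formylation (MgCl2, Et3N, paraformaldehyde, MeCN, reflux) would give 1,1′-dihydroxy-6,6′,8,8′-tetramethoxy-3,3′-dimethyl-4,4′-binaphthalene-2,2′-dicarbaldehyde F2, with C2 fixed by delivery from the phenoxide. Addition of MeMgBr (excess, THF, 0 °C) would give 2,2′-bis(1-hydroxyethyl)-6,6′,8,8′-tetramethoxy-3,3′-dimethyl-4,4′-binaphthalene-1,1′-diol F3. Benzylic oxidation (MnO2, CH2Cl2, or Dess–Martin periodinane) comes back to the route at 18.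

3. Step 6. The aldol may close in the wrong sense (aliphatic methyl enolate onto the aryl ketone, leading to a 2-naphthol), or a five-membered aldol may run across the 1,4-diketone unit before the first ring B is aromatic. The naphtholate may also be oxidised by air. Fallback: setting out from 8 and 9, ring B would be closed before the C4–C4′ bond exists. Diketone F1 (made as in the first fallback; it has no 1,4-dicarbonyl unit) would be cyclised with KOH in MeOH to 6,8-dimethoxy-3-methylnaphthalen-1-ol F4. Oxidative para–para phenol coupling (FeCl3 on silica, or di-tert-butyl peroxide in chlorobenzene, with Na2S2O4 to reduce any over-oxidised quinoid dimer) would then join C4 to C4′ and come back to the route at 16. C2-linked isomers would have to be separated.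

Further compounds
F1 | step 5 | 1-(2-acetyl-3,5-dimethoxyphenyl)propan-2-one | CC(=O)Cc1cc(OC)cc(OC)c1C(C)=O
F2 | step 8 | 1,1′-dihydroxy-6,6′,8,8′-tetramethoxy-3,3′-dimethyl-4,4′-binaphthalene-2,2′-dicarbaldehyde | O=Cc1c(C)c(-c2c(C)c(C=O)c(O)c3c(OC)cc(OC)cc23)c2cc(OC)cc(OC)c2c1O
F3 | step 8 | 2,2′-bis(1-hydroxyethyl)-6,6′,8,8′-tetramethoxy-3,3′-dimethyl-4,4′-binaphthalene-1,1′-diol (mixture of stereoisomers) | CC(O)c1c(C)c(-c2c(C)c(C(C)O)c(O)c3c(OC)cc(OC)cc23)c2cc(OC)cc(OC)c2c1O
F4 | step 6 | 6,8-dimethoxy-3-methylnaphthalen-1-ol | Cc1cc(O)c2c(OC)cc(OC)cc2c1
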